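## Structural features

The target is an unsymmetrical dimer of two α-hydroxy-α,β-dibenzyl-γ-butyrolactones. Ring A (guaiacyl) is the β-benzyl arene of the first lactone and ring B its α-benzyl arene; ring C is the β-benzyl arene of the second lactone and ring D (guaiacyl) its α-benzyl arene. Rings B and C are joined by a biaryl bond ortho to the phenolic oxygen on both sides, giving a 2,2'-dihydroxy-3,3'-dimethoxybiphenyl whose two para positions carry different benzylic carbons (Cα–CH2 on ring B, Cβ–CH2 on ring C). Each lactone has two adjacent stereocentres, the fully substituted carbinol C3 (R) and the tertiary carbon C4 (R); the C3 hydroxyl is cis to the C4 benzyl group and the two benzyl groups are trans. The fragile groups are four oxidisable phenols (two in a chelating biphenol), two base-sensitive lactones and two tertiary alcohols. C3 has no hydrogen and C4–H is not acidic, so neither centre can be corrected by epimerisation once the benzylic carbons are in place. The real difficulty is twofold: making the quaternary carbinol in one absolute sense and relaying it to C4, and telling four nearly identical guaiacyl rings apart so that only B and C are joined. The key step exploits the fact that C4 of each lactone bears two CH2 groups, the ring C5H2–O and the benzylic CH2: C4 can come from a prochiral CH(CH2OH)2 carbon on C3, one arm closing the lactone and the other later becoming the benzylic carbon.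

## Logic of the disconnections

28 to 27: three benzyl C–O bonds on the phenols of rings A, B and C are cut. The phenols must be masked during the couplings, and one neutral hydrogenolysis at the end removes all three. The forward step must spare lactones, tertiary alcohols and the biaryl.

27 to 26 and 19: the aryl–CH2 bond between ring C and C4 of the second lactone is cut. This splits the dimer into a biaryl-bearing monomer and a small lactone that carries both stereocentres of the second unit. The forward step must form a C(sp3)–C(sp2) bond without base or a strong nucleophile, which points to a reductive nickel coupling of two electrophiles.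

26 to 25 to 24: the two benzyl C–O bonds on rings B and C and the C–Br bond on ring C are cut. The bromide is introduced late, because only the free phenol of ring C directs it para. The forward bromination must choose ring C (free para position) over ring B (no free ortho or para position) and ring A (an ether).

24 to 22 and 23: the ring B–ring C biaryl bond is cut. Ring C then arrives as a catalogue boronic acid. The forward Suzuki coupling must tolerate two ortho-oxygenated partners and a lactone.

22 to 21: the C–I bond on ring B is cut. Ring B is the only free phenol in 21 and has a single free ortho position. The forward iodination must leave the ether ring A alone.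

21 to 19 and 20: the aryl–CH2 bond between ring A and C4 of the first lactone is cut, the same coupling as above. Ring A arrives benzylated while ring B is a free phenol, so the two guaiacyl rings of 21 are differentiated without extra steps. One building block, 19, serves both lactones.

19 to 18 to 17: the C–I bond goes back to C–OH and the free phenol back to its benzyl ether. The benzyl group is needed for the enolate chemistry earlier; it is removed before the iodide is made, under neutral conditions that cannot equilibrate C4.

17 to 13 (key disconnection): the acyl C2–O1 bond of the lactone is cut. C4 becomes a prochiral CH(CH2OH)2 carbon, masked as an acetonide, and C3 is the only stereocentre left. In the forward sense the bond made is this acyl C–O bond; both CH2–O bonds of the diol already exist. The forward step must select one of two diastereotopic hydroxymethyl groups under equilibrating conditions.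

13 to 12 to 11 to 7 and 8: the methyl ester goes back to the acylal, the C–H at the dioxane carbon back to C–O, and the bond between the quaternary carbon and the dioxane carbon is cut. A symmetrical ketone supplies the three-carbon unit without creating a stereocentre. A secondary alkyl electrophile could not alkylate this enolate, so addition to the ketone followed by deoxygenation is used. The forward aldol must occur anti to the tert-butyl group, and the hindered alkoxide is trapped as an oxalate in the same flask, so no separate acylation of the tertiary alcohol is needed.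

7 to 5 and 6, then 4, then 1: the acetal C–O bonds, the benzyl ether and the C–O bond (back to C–N) are cut. This reaches a chiral-pool amino acid. The forward steps need retention in the diazotisation and a pure cis acetal.

## Other disconnections considered

Alternative 1: The cut is at both Cα–Cβ bonds (C3–C4 of each lactone). It leads back to A1, a preformed biaryl with two allylic α-benzyloxy ester arms. Forward, double chelation-controlled enolisation and silylation (KN(SiMe3)2, Me3SiCl) would trigger two Ireland–Claisen rearrangements through chair transition states and give the bis-acid A2. Each propenyl group of A2 is a masked hydroxymethyl group (oxidative cleavage, reduction, lactonisation, hydrogenolysis).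
- In favour: all four stereocentres would be set in one operation by a well-understood suprafacial [3,3] shift, with the enolate geometry fixed by chelation. On stereochemical predictability this is better than the chosen plan, which relies on a thermodynamic bias of unknown size.
- Against: with the benzyloxy group equatorial in the chair, the cis relation between the C3 oxygen and the C4 benzyl group requires the arylmethyl group axial on the allyl terminus. A1 must therefore carry (Z)-alkenes and (R)-carbinol centres in both arms; (E)-alkenes would give the C4 epimers. Two congested bonds between a fully substituted enolate carbon and a branched allyl terminus must form in the same molecule. Both arms then need oxidative alkene cleavage next to four electron-rich arenes. The biaryl with four different side chains must exist first, so the ring differentiation problem is untouched.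
- Comparison: in structure, the chosen plan takes C3 from an amino acid while A1 builds it. In mechanism, kinetic pericyclic control stands against thermodynamic selection. In step economy, the two-directional stereo-defining step is the equal or the better, but the work before A1 and after A2 should make the whole longer.

Alternative 2: The cut is the ring B–ring C biaryl bond. It leads back to A3, two complete lactone monomers tied through their phenol oxygens by a di-tert-butylsilylene tether, with bromide on ring B and an ortho C–H on ring C. Forward, Pd(OAc)2-catalysed intramolecular C–H arylation would close the seven-membered dioxasilepine A4; fluoride and hydrogenolysis follow.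
- In favour: it is the most convergent union, joining two finished monomers at the latest stage, and here it is better than the chosen plan. The tether enforces cross-selectivity and regiochemistry (ring C has one ortho C–H) and protects both phenols.
- Against: it does not address the lactone stereocentres, so each half of A3 still needs a construction like step 7. The unsymmetrical silane must be assembled stepwise from two hindered phenols. The arylation needs base and heat in the presence of two lactones and two tertiary alcohols.
- Comparison: the chosen plan makes the same bond by a mild Suzuki coupling on 22 with a small boronic acid, which is more robust but less convergent because the second lactone is attached afterwards. Step counts are about equal (tether on and off against iodination, bromination and benzylation). The mechanisms differ: concerted metalation–deprotonation at an electron-rich arene against transmetalation.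

Alternative 3: The cut is at both Cβ–CH2(O) bonds (C4–C5 of each lactone). It leads back to the bis(acyloxymethyl xanthate) A5, which carries two (E)-styrenes on the quaternary carbinols. Forward, (Me3Si)3SiH and AIBN would generate two acyloxymethyl radicals that add 5-exo-trig to the styrene carbons next to the carbinols. The benzylic radicals are then reduced to give A6, the tetra-O-benzyl target.
- In favour: both rings, both C–C bonds and both β-stereocentres form in one late step, and A6 is one hydrogenolysis from the target. In end-game step economy this is better than the chosen plan. The sense of induction is expected to be the same (new benzyl group anti to the larger α-substituent).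
- Against: an ester prefers the conformation in which the radical cannot reach the alkene, so such cyclisations are slow and compete with premature reduction, and two must succeed in one molecule. A5 still needs both quaternary carbinols in enantiopure form, now as tertiary allylic alcohols, and two styrenes on the biaryl.
- Comparison: in structure, the chosen plan reaches C4 from a saturated prochiral carbon, while A5 reaches it from an alkene. In mechanism, an irreversible kinetic radical closure stands against a reversible, self-correcting lactonisation. The chosen plan has more steps after the ring closure but a simpler precursor.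

Key step: step 7

Assumption: rings are lettered A to D as defined under "Structural features", and 6, 8, 20 and 23 are bought as catalogue compounds.

## Steps

Step 1
Reactants: 1 3-O-methyl-L-DOPA
Product: 4 (S)-2-hydroxy-3-(4-hydroxy-3-methoxyphenyl)propanoic acid, via diazonium carboxylate 2 (not isolated), via α-lactone 3 (not isolated)
Conditions: NaNO2 (1.5 equiv), 1 M H2SO4, 0 → 23 °C
Reagents that add atoms: water, O
Why: Diazotisation of the α-amino acid; the carboxylate displaces N2 with inversion to give 3 and water opens 3 with a second inversion, so the (S) configuration should be retained. Cold dilute acid and slow nitrite addition keep nitrosation of the guaiacol ring slow.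

Step 2
Reactants: 4 (S)-2-hydroxy-3-(4-hydroxy-3-methoxyphenyl)propanoic acid
Product: 5 (S)-3-[4-(benzyloxy)-3-methoxyphenyl]-2-hydroxypropanoic acid
Conditions: BnBr (1.1 equiv), NaOH (2.5 equiv), EtOH/H2O, 50 °C; then 1 M HCl
Reagents that add atoms: benzyl bromide, BrCc1ccccc1
Why: Williamson ether synthesis; in aqueous base the phenoxide is the only strong nucleophile, and any benzyl ester is saponified by the excess hydroxide. The stereocentre is not touched.

Step 3
Reactants: 5 (S)-3-[4-(benzyloxy)-3-methoxyphenyl]-2-hydroxypropanoic acid; 6 pivalaldehyde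
Product: 7 (2S,5S)-5-[4-(benzyloxy)-3-methoxybenzyl]-2-tert-butyl-1,3-dioxolan-4-one
Conditions: TsOH·H2O (5 mol %), H2SO4 (cat.), pentane/CH2Cl2, reflux, Dean–Stark; recrystallisation
Reagents that add atoms: none
Why: Acid-catalysed acetalisation of an α-hydroxy acid (Seebach self-regeneration of stereocentres); the cis acetal is favoured and is purified by crystallisation, which stores the chirality in the new acetal carbon C2 (S). The cis purity fixes the enantiomeric purity of everything that follows.

Step 4
Reactants: 7 (2S,5S)-5-[4-(benzyloxy)-3-methoxybenzyl]-2-tert-butyl-1,3-dioxolan-4-one; 8 2,2-dimethyl-1,3-dioxan-5-one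
Product: 11 methyl 5-[(2S,4R)-4-[4-(benzyloxy)-3-methoxybenzyl]-2-tert-butyl-5-oxo-1,3-dioxolan-4-yl]-2,2-dimethyl-1,3-dioxan-5-yl oxalate, via lithium enolate 9 (not isolated), via lithium aldolate 10 (not isolated)
Conditions: LiN(i-Pr)2 (1.05 equiv), THF, −78 °C; 8 (1.3 equiv), −78 °C; then ClC(O)CO2Me (3 equiv), −78 → −20 °C
Reagents that add atoms: methyl chlorooxoacetate, COC(=O)C(=O)Cl
Why: Aldol addition of the planar enolate 9 to the doubly α-oxygenated, strongly electrophilic ketone 8 on the face opposite the tert-butyl group; the new C–C bond takes the place of the former C–H, so the quaternary centre should be (R), controlled by C2. The hindered alkoxide 10 is acylated in the flask by the very reactive acid chloride before retro-aldol cleavage can set in.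

Step 5
Reactants: 11 methyl 5-[(2S,4R)-4-[4-(benzyloxy)-3-methoxybenzyl]-2-tert-butyl-5-oxo-1,3-dioxolan-4-yl]-2,2-dimethyl-1,3-dioxan-5-yl oxalate
Product: 12 (2S,5R)-5-[4-(benzyloxy)-3-methoxybenzyl]-2-tert-butyl-5-(2,2-dimethyl-1,3-dioxan-5-yl)-1,3-dioxolan-4-one
Conditions: Bu3SnH (2 equiv), AIBN (0.2 equiv), PhMe, 110 °C
Reagents that add atoms: none
Why: Radical deoxygenation of a tertiary methyl oxalate (Barton–McCombie-type chain); the tertiary dioxanyl radical abstracts hydrogen from Bu3SnH. The carbon formed has two identical CH2O arms and is not stereogenic; benzyl ether, acetonide and acylal are inert to tin radicals.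

Step 6
Reactants: 12 (2S,5R)-5-[4-(benzyloxy)-3-methoxybenzyl]-2-tert-butyl-5-(2,2-dimethyl-1,3-dioxan-5-yl)-1,3-dioxolan-4-one
Product: 13 methyl (2R)-3-[4-(benzyloxy)-3-methoxyphenyl]-2-(2,2-dimethyl-1,3-dioxan-5-yl)-2-hydroxypropanoate
Conditions: NaOMe (0.3 equiv), MeOH, 0 → 23 °C
Reagents that add atoms: methanol, CO
Why: Base-catalysed transesterification; methoxide opens the activated acylal carbonyl and the hemiacetal alkoxide expels pivalaldehyde, leaving the tertiary alcohol. The quaternary centre has no α-hydrogen and the acetonide is stable to base.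

Step 7
Reactants: 13 methyl (2R)-3-[4-(benzyloxy)-3-methoxyphenyl]-2-(2,2-dimethyl-1,3-dioxan-5-yl)-2-hydroxypropanoate
Product: 17 (3R,4R)-3-[4-(benzyloxy)-3-methoxybenzyl]-3-hydroxy-4-(hydroxymethyl)oxolan-2-one, via triol ester 14 (not isolated), via epimeric lactone 15 (not isolated), via bridged hemiorthoester 16 (not isolated)
Conditions: TsOH·H2O (0.2 equiv), MeOH, 23 °C; evaporate; PhMe, 60 °C
Reagents that add atoms: none
Why: TsOH in methanol removes the acetonide by transacetalisation and gives 14; after the solvent switch either primary hydroxyl attacks the protonated ester carbonyl and methanol is lost, closing the γ-lactone in a 5-exo-trig acyl substitution that forms the acyl C–O bond (the CH2–O bonds are already present). The closest known reaction type is the acid-catalysed equilibrating lactonisation of diol esters that selects one of two diastereotopic hydroxymethyl groups. Lactones 15 and 17 should stay in equilibrium, because the free hydroxymethyl group of each adds to the lactone carbonyl to give 16, a 2,6-dioxabicyclo[2.2.1]heptan-1-ol with both ring oxygens on the former carbonyl carbon, which can open in either direction. The new stereocentre C4 is therefore set under thermodynamic control by the preset quaternary centre C3. In 17 the free CH2OH is cis to the small hydroxyl and trans to the arylmethyl group, whereas in 15 it is cis to the arylmethyl group and suffers a vicinal cis carbon–carbon interaction. A hydrogen bond between the cis hydroxyl groups in toluene should add to this preference, and removing methanol keeps the open ester from competing. The selectivity needed is between the two hydroxymethyl groups, and it rests on the size difference between OH and arylmethyl at C3; C3 cannot epimerise, and the tertiary hydroxyl could only close a three-membered ring. Any 15 that remains is returned to the same conditions.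

Step 8
Reactants: 17 (3R,4R)-3-[4-(benzyloxy)-3-methoxybenzyl]-3-hydroxy-4-(hydroxymethyl)oxolan-2-one
Product: 18 (3R,4R)-3-hydroxy-3-(4-hydroxy-3-methoxybenzyl)-4-(hydroxymethyl)oxolan-2-one
Conditions: H2 (1 atm), 10% Pd/C, EtOAc, 23 °C
Reagents that add atoms: none
Why: Hydrogenolysis of the benzyl aryl ether; the medium is neutral, so the lactone cannot translactonise and C4 keeps its configuration.

Step 9
Reactants: 18 (3R,4R)-3-hydroxy-3-(4-hydroxy-3-methoxybenzyl)-4-(hydroxymethyl)oxolan-2-one
Product: 19 (3R,4R)-3-hydroxy-3-(4-hydroxy-3-methoxybenzyl)-4-(iodomethyl)oxolan-2-one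
Conditions: PPh3 (1.3 equiv), I2 (1.25 equiv), imidazole (2.5 equiv), THF, 0 → 23 °C (reagents premixed)
Reagents that add atoms: iodine, II
Why: Appel-type iodination; only the primary alcohol forms an alkoxyphosphonium ion that iodide can displace, the tertiary alcohol being too hindered and the phenol not displaceable. With the second hydroxymethyl group gone, C4 can no longer equilibrate.

Step 10
Reactants: 19 (3R,4R)-3-hydroxy-3-(4-hydroxy-3-methoxybenzyl)-4-(iodomethyl)oxolan-2-one; 20 1-(benzyloxy)-4-bromo-2-methoxybenzene
Product: 21 (3R,4R)-4-[4-(benzyloxy)-3-methoxybenzyl]-3-hydroxy-3-(4-hydroxy-3-methoxybenzyl)oxolan-2-one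
Conditions: NiBr2·dme (10 mol %), 4,4'-di-tert-butyl-2,2'-bipyridine (10 mol %), Zn (2 equiv), NaI (0.25 equiv), DMA, 60 °C
Reagents that add atoms: none
Why: Nickel-catalysed reductive cross-electrophile coupling; zerovalent nickel adds to the aryl bromide, the primary radical from 19 is captured by the arylnickel species, and reductive elimination from trivalent nickel forms the C(sp3)–C(sp2) bond with Zn as reductant. The medium is not basic, so phenol, tertiary alcohol and lactone should be tolerated; the radical is exocyclic to C4, so no stereocentre is touched.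

Step 11
Reactants: 21 (3R,4R)-4-[4-(benzyloxy)-3-methoxybenzyl]-3-hydroxy-3-(4-hydroxy-3-methoxybenzyl)oxolan-2-one
Product: 22 (3R,4R)-4-[4-(benzyloxy)-3-methoxybenzyl]-3-hydroxy-3-(4-hydroxy-3-iodo-5-methoxybenzyl)oxolan-2-one
Conditions: I2 (1.05 equiv), NaHCO3 (2 equiv), THF/H2O, 0 → 23 °C
Reagents that add atoms: iodine, II
Why: Electrophilic iodination through the phenoxide; only ring B is a free phenol, and it has one free ortho position and a blocked para position. The ether ring A does not react under these mildly basic conditions.

Step 12
Reactants: 22 (3R,4R)-4-[4-(benzyloxy)-3-methoxybenzyl]-3-hydroxy-3-(4-hydroxy-3-iodo-5-methoxybenzyl)oxolan-2-one; 23 (2-hydroxy-3-methoxyphenyl)boronic acid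
Product: 24 (3R,4R)-4-[4-(benzyloxy)-3-methoxybenzyl]-3-[(2,2'-dihydroxy-3,3'-dimethoxybiphenyl-5-yl)methyl]-3-hydroxyoxolan-2-one
Conditions: Pd(OAc)2 (5 mol %), SPhos (10 mol %), K3PO4 (3 equiv), 23 (1.5 equiv), THF/H2O, 50 °C
Reagents that add atoms: none
Why: Suzuki–Miyaura coupling; zerovalent palladium with the bulky electron-rich biarylphosphine adds to the aryl iodide and should cope with two ortho-oxygenated partners, the excess of 23 covering protodeboronation. A mildly acidic work-up recloses any lactone opened by the base, which has no stereochemical consequence because only one hydroxyl can close.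

Step 13
Reactants: 24 (3R,4R)-4-[4-(benzyloxy)-3-methoxybenzyl]-3-[(2,2'-dihydroxy-3,3'-dimethoxybiphenyl-5-yl)methyl]-3-hydroxyoxolan-2-one
Product: 25 (3R,4R)-4-[4-(benzyloxy)-3-methoxybenzyl]-3-[(5'-bromo-2,2'-dihydroxy-3,3'-dimethoxybiphenyl-5-yl)methyl]-3-hydroxyoxolan-2-one
Conditions: NBS (1.0 equiv), MeCN, −20 → 0 °C
Reagents that add atoms: N-bromosuccinimide, O=C1CCC(=O)N1Br
Why: Electrophilic bromination para to the free phenol of ring C, the only phenol with a free para position. Ring B has all ortho and para positions substituted, ring A is only an ether, and the position para to the ring C methoxy group is shielded by the neighbouring aryl group.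

Step 14
Reactants: 25 (3R,4R)-4-[4-(benzyloxy)-3-methoxybenzyl]-3-[(5'-bromo-2,2'-dihydroxy-3,3'-dimethoxybiphenyl-5-yl)methyl]-3-hydroxyoxolan-2-one
Product: 26 (3R,4R)-4-[4-(benzyloxy)-3-methoxybenzyl]-3-{[2,2'-bis(benzyloxy)-5'-bromo-3,3'-dimethoxybiphenyl-5-yl]methyl}-3-hydroxyoxolan-2-one
Conditions: BnBr (2.5 equiv), K2CO3 (3 equiv), DMF, 40 °C
Reagents that add atoms: benzyl bromide, BrCc1ccccc1
Why: Williamson ether synthesis on both phenols; K2CO3 does not deprotonate the tertiary alcohol. This removes the acidic, chelating biphenol before the second nickel coupling.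

Step 15
Reactants: 26 (3R,4R)-4-[4-(benzyloxy)-3-methoxybenzyl]-3-{[2,2'-bis(benzyloxy)-5'-bromo-3,3'-dimethoxybiphenyl-5-yl]methyl}-3-hydroxyoxolan-2-one; 19 (3R,4R)-3-hydroxy-3-(4-hydroxy-3-methoxybenzyl)-4-(iodomethyl)oxolan-2-one
Product: 27 (3R,4R)-3-{[2,2'-bis(benzyloxy)-5'-{[(3R,4R)-4-hydroxy-4-(4-hydroxy-3-methoxybenzyl)-5-oxooxolan-3-yl]methyl}-3,3'-dimethoxybiphenyl-5-yl]methyl}-4-[4-(benzyloxy)-3-methoxybenzyl]-3-hydroxyoxolan-2-one
Conditions: NiBr2·dme (10 mol %), 4,4'-di-tert-butyl-2,2'-bipyridine (10 mol %), Zn (2 equiv), NaI (0.25 equiv), 19 (1.5 equiv), DMA, 60 °C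
Reagents that add atoms: none
Why: The same nickel-catalysed reductive cross-electrophile coupling as in step 10; the ring C bromide is para to a benzyloxy group and has two free ortho positions, so oxidative addition is unhindered. The CH2 radical from 19 is trans to the C3 arylmethyl group, which disfavours attack on its own arene, and both stereocentres of the second lactone arrive unchanged.

Step 16
Reactants: 27 (3R,4R)-3-{[2,2'-bis(benzyloxy)-5'-{[(3R,4R)-4-hydroxy-4-(4-hydroxy-3-methoxybenzyl)-5-oxooxolan-3-yl]methyl}-3,3'-dimethoxybiphenyl-5-yl]methyl}-4-[4-(benzyloxy)-3-methoxybenzyl]-3-hydroxyoxolan-2-one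
Product: 28 (3R,4R)-3-{[2,2'-dihydroxy-5'-{[(3R,4R)-4-hydroxy-4-(4-hydroxy-3-methoxybenzyl)-5-oxooxolan-3-yl]methyl}-3,3'-dimethoxybiphenyl-5-yl]methyl}-3-hydroxy-4-(4-hydroxy-3-methoxybenzyl)oxolan-2-one
Conditions: H2 (1 atm), 10% Pd/C, EtOAc/EtOH, 23 °C
Reagents that add atoms: none
Why: Hydrogenolysis of the three benzyl aryl ethers under neutral conditions; lactones, tertiary alcohols and the biaryl are inert and no stereocentre is involved.

## Compound list

1 | 3-O-methyl-L-DOPA, (S)-2-amino-3-(4-hydroxy-3-methoxyphenyl)propanoic acid | COc1cc(C[C@H](N)C(=O)O)ccc1O | starting material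
2 | diazonium carboxylate (not isolated), (S)-1-carboxylato-2-(4-hydroxy-3-methoxyphenyl)ethanediazonium | COc1cc(C[C@H]([N+]#N)C(=O)[O-])ccc1O | intermediate
3 | α-lactone (not isolated), (R)-3-(4-hydroxy-3-methoxybenzyl)oxiran-2-one | COc1cc(C[C@H]2OC2=O)ccc1O | intermediate
4 | (S)-2-hydroxy-3-(4-hydroxy-3-methoxyphenyl)propanoic acid | COc1cc(C[C@H](O)C(=O)O)ccc1O | intermediate
5 | (S)-3-[4-(benzyloxy)-3-methoxyphenyl]-2-hydroxypropanoic acid | COc1cc(C[C@H](O)C(=O)O)ccc1OCc1ccccc1 | intermediate
6 | pivalaldehyde | CC(C)(C)C=O | starting material
7 | (2S,5S)-5-[4-(benzyloxy)-3-methoxybenzyl]-2-tert-butyl-1,3-dioxolan-4-one (cis) | O=C1O[C@@H](C(C)(C)C)O[C@H]1Cc1ccc(OCc2ccccc2)c(OC)c1 | intermediate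
8 | 2,2-dimethyl-1,3-dioxan-5-one | CC1(C)OCC(=O)CO1 | starting material
9 | lithium enolate (not isolated), lithium (2S)-5-[4-(benzyloxy)-3-methoxybenzyl]-2-tert-butyl-1,3-dioxol-4-olate | [Li]OC1=C(Cc2ccc(OCc3ccccc3)c(OC)c2)O[C@H](C(C)(C)C)O1 | intermediate
10 | lithium aldolate (not isolated), lithium 5-[(2S,4R)-4-[4-(benzyloxy)-3-methoxybenzyl]-2-tert-butyl-5-oxo-1,3-dioxolan-4-yl]-2,2-dimethyl-1,3-dioxan-5-olate | O=C1O[C@@H](C(C)(C)C)O[C@@]1(C2(O[Li])COC(C)(C)OC2)Cc1ccc(OCc2ccccc2)c(OC)c1 | intermediate
11 | methyl 5-[(2S,4R)-4-[4-(benzyloxy)-3-methoxybenzyl]-2-tert-butyl-5-oxo-1,3-dioxolan-4-yl]-2,2-dimethyl-1,3-dioxan-5-yl oxalate | O=C1O[C@@H](C(C)(C)C)O[C@@]1(C2(OC(=O)C(=O)OC)COC(C)(C)OC2)Cc1ccc(OCc2ccccc2)c(OC)c1 | intermediate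
12 | (2S,5R)-5-[4-(benzyloxy)-3-methoxybenzyl]-2-tert-butyl-5-(2,2-dimethyl-1,3-dioxan-5-yl)-1,3-dioxolan-4-one | O=C1O[C@@H](C(C)(C)C)O[C@@]1(C2COC(C)(C)OC2)Cc1ccc(OCc2ccccc2)c(OC)c1 | intermediate
13 | methyl (2R)-3-[4-(benzyloxy)-3-methoxyphenyl]-2-(2,2-dimethyl-1,3-dioxan-5-yl)-2-hydroxypropanoate (precursor of the key step) | COC(=O)[C@@](O)(Cc1ccc(OCc2ccccc2)c(OC)c1)C1COC(C)(C)OC1 | intermediate
14 | triol ester (not isolated), methyl (2R)-3-[4-(benzyloxy)-3-methoxyphenyl]-2-(1,3-dihydroxypropan-2-yl)-2-hydroxypropanoate | COC(=O)[C@@](O)(Cc1ccc(OCc2ccccc2)c(OC)c1)C(CO)CO | intermediate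
15 | epimeric lactone (not isolated), (3R,4S)-3-[4-(benzyloxy)-3-methoxybenzyl]-3-hydroxy-4-(hydroxymethyl)oxolan-2-one | OC[C@H]1COC(=O)[C@@]1(O)Cc1ccc(OCc2ccccc2)c(OC)c1 | intermediate
16 | bridged hemiorthoester (not isolated), 7-[4-(benzyloxy)-3-methoxybenzyl]-2,6-dioxabicyclo[2.2.1]heptane-1,7-diol, 7-hydroxyl syn to the bridge that opens to the CH2OH of 17 | O2C[C@@H]1CO[C@@]2(O)[C@@]1(O)Cc1ccc(OCc2ccccc2)c(OC)c1 | intermediate
17 | (3R,4R)-3-[4-(benzyloxy)-3-methoxybenzyl]-3-hydroxy-4-(hydroxymethyl)oxolan-2-one (product of the key step) | OC[C@@H]1COC(=O)[C@@]1(O)Cc1ccc(OCc2ccccc2)c(OC)c1 | intermediate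
18 | (3R,4R)-3-hydroxy-3-(4-hydroxy-3-methoxybenzyl)-4-(hydroxymethyl)oxolan-2-one | OC[C@@H]1COC(=O)[C@@]1(O)Cc1ccc(O)c(OC)c1 | intermediate
19 | (3R,4R)-3-hydroxy-3-(4-hydroxy-3-methoxybenzyl)-4-(iodomethyl)oxolan-2-one | IC[C@@H]1COC(=O)[C@@]1(O)Cc1ccc(O)c(OC)c1 | intermediate
20 | 1-(benzyloxy)-4-bromo-2-methoxybenzene | COc1cc(Br)ccc1OCc1ccccc1 | starting material
21 | (3R,4R)-4-[4-(benzyloxy)-3-methoxybenzyl]-3-hydroxy-3-(4-hydroxy-3-methoxybenzyl)oxolan-2-one | COc1cc(C[C@@H]2COC(=O)[C@@]2(O)Cc2ccc(O)c(OC)c2)ccc1OCc1ccccc1 | intermediate
22 | (3R,4R)-4-[4-(benzyloxy)-3-methoxybenzyl]-3-hydroxy-3-(4-hydroxy-3-iodo-5-methoxybenzyl)oxolan-2-one | COc1cc(C[C@@H]2COC(=O)[C@@]2(O)Cc2cc(I)c(O)c(OC)c2)ccc1OCc1ccccc1 | intermediate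
23 | (2-hydroxy-3-methoxyphenyl)boronic acid | COc1cccc(B(O)O)c1O | starting material
24 | (3R,4R)-4-[4-(benzyloxy)-3-methoxybenzyl]-3-[(2,2'-dihydroxy-3,3'-dimethoxybiphenyl-5-yl)methyl]-3-hydroxyoxolan-2-one | COc1cc(C[C@@H]2COC(=O)[C@@]2(O)Cc2cc(OC)c(O)c(-c3cccc(OC)c3O)c2)ccc1OCc1ccccc1 | intermediate
25 | (3R,4R)-4-[4-(benzyloxy)-3-methoxybenzyl]-3-[(5'-bromo-2,2'-dihydroxy-3,3'-dimethoxybiphenyl-5-yl)methyl]-3-hydroxyoxolan-2-one | COc1cc(C[C@@H]2COC(=O)[C@@]2(O)Cc2cc(OC)c(O)c(-c3cc(Br)cc(OC)c3O)c2)ccc1OCc1ccccc1 | intermediate
26 | (3R,4R)-4-[4-(benzyloxy)-3-methoxybenzyl]-3-{[2,2'-bis(benzyloxy)-5'-bromo-3,3'-dimethoxybiphenyl-5-yl]methyl}-3-hydroxyoxolan-2-one | COc1cc(C[C@@H]2COC(=O)[C@@]2(O)Cc2cc(OC)c(OCc3ccccc3)c(-c3cc(Br)cc(OC)c3OCc3ccccc3)c2)ccc1OCc1ccccc1 | intermediate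
27 | tri-O-benzyl ether of the target (benzyl on the phenols of rings A, B and C; (3R,4R) in both lactones) | COc1cc(C[C@@H]2COC(=O)[C@@]2(O)Cc2cc(OC)c(OCc3ccccc3)c(-c3cc(C[C@@H]4COC(=O)[C@@]4(O)Cc4ccc(O)c(OC)c4)cc(OC)c3OCc3ccccc3)c2)ccc1OCc1ccccc1 | intermediate
28 | CNP0218652.1, (3R,4R)-3-{[2,2'-dihydroxy-5'-{[(3R,4R)-4-hydroxy-4-(4-hydroxy-3-methoxybenzyl)-5-oxooxolan-3-yl]methyl}-3,3'-dimethoxybiphenyl-5-yl]methyl}-3-hydroxy-4-(4-hydroxy-3-methoxybenzyl)oxolan-2-one | COc1cc(C[C@@H]2COC(=O)[C@@]2(O)Cc2cc(OC)c(O)c(-c3cc(C[C@@H]4COC(=O)[C@@]4(O)Cc4ccc(O)c(OC)c4)cc(OC)c3O)c2)ccc1O | target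

## Step count and least certain steps

Total: 16 steps. Longest linear sequence: 16 steps (1 to 28). Iodide 19 enters twice, at steps 10 and 15, so both lactones come from one chain of intermediates.

Step 7 (key step). The thermodynamic bias between the two diastereotopic hydroxymethyl groups may be too small, so that closure through the wrong oxygen keeps a sizeable share of the material as 15. The energy gap rests only on the difference between OH and arylmethyl at C3 and is not calibrated for this substrate. Fallback, setting out from 13 and returning at 17: after the acetonide has been removed, phenylboronic acid is added to the equilibrating lactones in toluene with TsOH and azeotropic removal of water. Only the lactone with the tertiary hydroxyl and the CH2OH cis can close a six-membered boronic ester, so the equilibrium through 16 should drain into the cis-fused cyclic phenylboronate F1. Transesterification with pinacol at 23 °C, without acid, then releases 17 with no chance to re-equilibrate. A covalent ring-fusion trap thus replaces the intrinsic conformational preference.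

Step 4. The congested aldolate 10 may revert to 7 and 8 before it is acylated, or acylation of the hindered tertiary alkoxide may remain incomplete, returning starting dioxolanone. Fallback, setting out from 7 and 8 and returning at 12 (11 and step 5 are bypassed): the aldolate is quenched at −78 °C with acetic acid and the tertiary alcohol F2 is isolated. The Burgess reagent dehydrates F2 by syn-elimination; the only β-hydrogens are on the dioxane CH2 groups, so the enol ether F3 is expected. Hydrogenation over 5% Rh/Al2O3 (H2, EtOAc), which spares the benzyl ether, then gives 12 without creating a stereocentre. The same detour serves if the tin hydride reduction of step 5 is diverted by fragmentation of the tertiary radical.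

Step 15 (the same concern applies to step 10). Homocoupling of either partner or hydrodehalogenation of 19 may outrun the cross-coupling, because the electron-rich aryl bromide adds slowly to zerovalent nickel while the iodide is consumed; this would waste the valuable bromide 26. Fallback, setting out from 19 and 26 and returning at 27: a palladium-catalysed Negishi-type coupling in water. Zn dust with TMEDA in an aqueous surfactant medium inserts into the C–I bond of 19 to give the alkylzinc iodide F4. F4 is transmetalated at once to the arylpalladium bromide formed from 26 with PdCl2[P(t-Bu)2(4-Me2NC6H4)]2 at 23 °C. A polar two-electron C–C bond formation replaces the radical capture, and the aqueous medium tolerates the phenol and the tertiary alcohol.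

Step 1. Nitrosation or oxidation of the electron-rich free guaiacol ring by nitrous acid may compete with diazotisation of the amine. Fallback, setting out from 1 and returning at 5 (4 is bypassed): the phenol is benzylated first through the copper chelate of the amino acid (CuSO4, NaOH; BnBr; then decomplexation) to give O-benzyl-3-O-methyl-L-DOPA F5. The same diazotisation (NaNO2, H2SO4, aqueous dioxane) then gives 5 with retention through the corresponding α-lactone. The ring is then an aryl ether and far less prone to nitrosation.

## Further compounds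

F1 | step 7 | cyclic phenylboronate of 17 (2-phenyl-1,3,2-dioxaborinane cis-fused to the lactone across the tertiary hydroxyl and the hydroxymethyl group) | O2C[C@@H]1COC(=O)[C@@]1(OB2c3ccccc3)Cc1ccc(OCc2ccccc2)c(OC)c1
F2 | step 4 | (2S,5R)-5-[4-(benzyloxy)-3-methoxybenzyl]-2-tert-butyl-5-(5-hydroxy-2,2-dimethyl-1,3-dioxan-5-yl)-1,3-dioxolan-4-one | O=C1O[C@@H](C(C)(C)C)O[C@@]1(C2(O)COC(C)(C)OC2)Cc1ccc(OCc2ccccc2)c(OC)c1
F3 | step 4 | (2S,5R)-5-[4-(benzyloxy)-3-methoxybenzyl]-2-tert-butyl-5-(2,2-dimethyl-4H-1,3-dioxin-5-yl)-1,3-dioxolan-4-one | O=C1O[C@@H](C(C)(C)C)O[C@@]1(C2=COC(C)(C)OC2)Cc1ccc(OCc2ccccc2)c(OC)c1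
F4 | step 15 | {[(3R,4R)-4-hydroxy-4-(4-hydroxy-3-methoxybenzyl)-5-oxooxolan-3-yl]methyl}zinc iodide | I[Zn]C[C@@H]1COC(=O)[C@@]1(O)Cc1ccc(O)c(OC)c1
F5 | step 1 | O-benzyl-3-O-methyl-L-DOPA, (S)-2-amino-3-[4-(benzyloxy)-3-methoxyphenyl]propanoic acid | COc1cc(C[C@H](N)C(=O)O)ccc1OCc1ccccc1
A1 | alternative 1 | biaryl bis[(R,Z)-allylic (S)-2-benzyloxy-3-arylpropanoate], substrate of the double Ireland–Claisen rearrangement | COc1cc(C/C=C\[C@@H](C)OC(=O)[C@@H](OCc2ccccc2)Cc2cc(OC)c(OCc3ccccc3)c(-c3cc(C/C=C\[C@@H](C)OC(=O)[C@@H](OCc4ccccc4)Cc4ccc(OCc5ccccc5)c(OC)c4)cc(OC)c3OCc3ccccc3)c2)ccc1OCc1ccccc1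
A2 | alternative 1 | biaryl bis(α-benzyloxy β-propenyl carboxylic acid) | COc1cc(C[C@H](/C=C/C)[C@@](OCc2ccccc2)(C(=O)O)Cc2cc(OC)c(OCc3ccccc3)c(-c3cc(C[C@H](/C=C/C)[C@@](OCc4ccccc4)(C(=O)O)Cc4ccc(OCc5ccccc5)c(OC)c4)cc(OC)c3OCc3ccccc3)c2)ccc1OCc1ccccc1
A3 | alternative 2 | bis(aryloxy)di-tert-butylsilane of the two monomers (bromide on ring B, C–H on ring C) | COc1cc(C[C@@H]2COC(=O)[C@@]2(O)Cc2cc(OC)c(O[Si](C(C)(C)C)(C(C)(C)C)Oc3ccc(C[C@@H]4COC(=O)[C@@]4(O)Cc4ccc(OCc5ccccc5)c(OC)c4)cc3OC)c(Br)c2)ccc1OCc1ccccc1
A4 | alternative 2 | dioxasilepine-bridged dimer, rings A and D benzylated | COc1cc(C[C@@H]2COC(=O)[C@@]2(O)Cc2cc(OC)c3O[Si](C(C)(C)C)(C(C)(C)C)Oc4c(OC)cc(C[C@@H]5COC(=O)[C@@]5(O)Cc5ccc(OCc6ccccc6)c(OC)c5)cc4-c3c2)ccc1OCc1ccccc1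
A5 | alternative 3 | bis(acyloxymethyl xanthate) with two (E)-styrenes on the (R)-carbinols | COc1cc(/C=C/[C@](O)(Cc2cc(OC)c(OCc3ccccc3)c(-c3cc(/C=C/[C@](O)(Cc4ccc(OCc5ccccc5)c(OC)c4)C(=O)OCSC(=S)OCC)cc(OC)c3OCc3ccccc3)c2)C(=O)OCSC(=S)OCC)ccc1OCc1ccccc1
A6 | alternative 3 | tetra-O-benzyl target | COc1cc(C[C@@H]2COC(=O)[C@@]2(O)Cc2cc(OC)c(OCc3ccccc3)c(-c3cc(C[C@@H]4COC(=O)[C@@]4(O)Cc4ccc(OCc5ccccc5)c(OC)c4)cc(OC)c3OCc3ccccc3)c2)ccc1OCc1ccccc1
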